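**Plan**

- Retrosynthetic cuts: the four O–CH3 bonds; the ring A C–O bond to the ring B oxygen (closure of the 17-membered macrocycle); in ring C the C4–O bond, the C1–CH2 bond of the bridge to ring B and the C2–O bond to ring D; the CH2–CH2 bridge between rings D and A (as a C=C).
- Enabling feature: in ring C the aryloxy carbon C2 lies between the bridge carbon C1 and the hydroxylated C3. This is the pattern of C2 of cyclohexane-1,3-dione between its two carbonyls, so the C2–O bond can be made on a diazo dione and the arene built afterwards.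
- Forward order: rings D and A are joined to a bibenzyl phenol (Wittig, diimide), and O–H insertion attaches the dione to the ring D oxygen. An enol ether and Grignard addition then bring ring B onto C1, dehydrogenation turns the six-membered ring into ring C, and formylation/Dakin adds the C4 hydroxyl.
- Rings: ring C is the only carbocycle made (from cyclohexane-1,3-dione, aromatised in step 9). The macrocycle closes in the penultimate step by Ullmann etherification, and BBr3 then frees the four hydroxyls.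
- Stereochemistry: the target has no stereocentre and no stable axis. The stilbene geometry is erased by reduction and the racemic sp3 centres of intermediates disappear on aromatisation.

Key step: step 5

Remark: the 2-aryloxy dione from the key step is written as the diketone although it should exist mainly as its enol; its two carbonyls are equivalent by symmetry, so only one methyl enol ether can form.

**Step 1**
Reactants: 1 2-hydroxybenzyl alcohol
Product: 2 (2-hydroxybenzyl)triphenylphosphonium bromide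
Conditions: PPh3·HBr, MeCN, reflux
Reagents that add atoms: triphenylphosphine hydrobromide, [Br-].[PH+](c1ccccc1)(c1ccccc1)c1ccccc1
Why: Acid-promoted substitution of the benzylic hydroxyl by PPh3 (phosphonium salt formation via the o-hydroxybenzyl cation) is a standard entry to this Wittig salt and leaves the phenol free.

**Step 2**
Reactants: 2 (2-hydroxybenzyl)triphenylphosphonium bromide; 3 3-bromo-4,5-dimethoxybenzaldehyde
Product: 4 2-[2-(3-bromo-4,5-dimethoxyphenyl)ethenyl]phenol (E/Z mixture)
Conditions: KOtBu (2.2 equiv), THF, 0 °C to rt; aq. NH4Cl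
Reagents that add atoms: none
Why: Wittig olefination of the phenoxide ylide (two equivalents of base) with the aryl aldehyde should give the stilbene, whose E/Z ratio is irrelevant because the double bond is reduced next.

**Step 3**
Reactants: 4 2-[2-(3-bromo-4,5-dimethoxyphenyl)ethenyl]phenol
Product: 5 2-[2-(3-bromo-4,5-dimethoxyphenyl)ethyl]phenol
Conditions: TsNHNH2 (5 equiv), NaOAc, THF/H2O, reflux
Reagents that add atoms: none
Why: Diimide reduction, with diimide generated from the sulfonyl hydrazide, saturates the stilbene by concerted hydrogen transfer and, unlike hydrogenation over palladium, should leave the C–Br bond intact.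

**Step 4**
Reactants: 6 cyclohexane-1,3-dione
Product: 7 2-diazocyclohexane-1,3-dione
Conditions: p-ABSA, Et3N, MeCN, 0 °C to rt
Reagents that add atoms: 4-acetamidobenzenesulfonyl azide (p-ABSA), CC(=O)Nc1ccc(cc1)S(=O)(=O)N=[N+]=[N-]
Why: Regitz diazo transfer to the doubly activated methylene of a 1,3-dione under amine base is reliable and should give the stable diazo dione.

**Step 5**
Reactants: 5 2-[2-(3-bromo-4,5-dimethoxyphenyl)ethyl]phenol; 7 2-diazocyclohexane-1,3-dione
Product: 8 2-{2-[2-(3-bromo-4,5-dimethoxyphenyl)ethyl]phenoxy}cyclohexane-1,3-dione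
Conditions: Rh2(OAc)4 (2 mol %), PhF, 70 °C, slow addition of 7 (1.3 equiv) to 5 and catalyst
Reagents that add atoms: none
Why: Rh2(OAc)4, a carboxylate dimer of divalent rhodium, expels N2 from 7 to give an electrophilic carbenoid flanked by two carbonyls; the phenol oxygen of 5 adds to the carbenoid carbon to form an oxonium ylide, and a proton shift releases the catalyst and leaves the C2–O bond of the future ring C. The closest known reaction type is the rhodium-carboxylate-catalysed O–H insertion of 2-diazo-1,3-dicarbonyl compounds into phenols and alcohols. No ring is closed and no stereocentre is formed, since C2 of 8 is an enolisable carbon on a mirror plane. The step needs O–H insertion to outrun Wolff ring contraction, attack on the electron-rich rings A and D (C–H insertion or cyclopropanation) and a second insertion into the enol OH of 8. The free phenol is the most nucleophilic site of 5, the acceptor/acceptor carbenoid resists rearrangement at 70 °C, fluorobenzene is inert towards it, and slow addition of 7 keeps 5 in excess over the carbenoid.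

**Step 6**
Reactants: 8 2-{2-[2-(3-bromo-4,5-dimethoxyphenyl)ethyl]phenoxy}cyclohexane-1,3-dione
Product: 9 2-{2-[2-(3-bromo-4,5-dimethoxyphenyl)ethyl]phenoxy}-3-methoxycyclohex-2-en-1-one
Conditions: TMSCHN2, MeOH/PhMe, 0 °C to rt
Reagents that add atoms: (trimethylsilyl)diazomethane, C[Si](C)(C)C=[N+]=[N-]
Why: O-Methylation of the acidic enol by the diazoalkane (protonation, then methyl transfer) avoids C-alkylation at the substituted C2, and the symmetry of 8 allows only one vinylogous ester.

**Step 7**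
Reactants: 10 2-[4-(benzyloxy)phenyl]ethanol
Product: 11 1-(benzyloxy)-4-(2-bromoethyl)benzene
Conditions: CBr4, PPh3, CH2Cl2, 0 °C
Reagents that add atoms: tetrabromomethane, BrC(Br)(Br)Br
Why: Appel bromination converts the primary alcohol into the bromide under neutral conditions that leave the benzyl ether untouched.

**Step 8**
Reactants: 9 2-{2-[2-(3-bromo-4,5-dimethoxyphenyl)ethyl]phenoxy}-3-methoxycyclohex-2-en-1-one; 11 1-(benzyloxy)-4-(2-bromoethyl)benzene
Product: 14 3-{2-[4-(benzyloxy)phenyl]ethyl}-2-{2-[2-(3-bromo-4,5-dimethoxyphenyl)ethyl]phenoxy}cyclohex-2-en-1-one, via Grignard reagent 12 (not isolated), via tertiary carbinol 13 (not isolated)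
Conditions: 11, Mg, THF, rt to 40 °C; then 9, THF, 0 °C to rt; then 1 M HCl, rt
Reagents that add atoms: water, O
Why: Stork–Danheiser sequence, in which the primary alkyl Grignard reagent adds 1,2 to the vinylogous ester carbonyl without exchanging the electron-rich aryl bromide, and aqueous acid then hydrolyses the enol ether and dehydrates the carbinol to the transposed 3-alkyl-2-aryloxy enone.

**Step 9**
Reactants: 14 3-{2-[4-(benzyloxy)phenyl]ethyl}-2-{2-[2-(3-bromo-4,5-dimethoxyphenyl)ethyl]phenoxy}cyclohex-2-en-1-one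
Product: 18 3-{2-[4-(benzyloxy)phenyl]ethyl}-2-{2-[2-(3-bromo-4,5-dimethoxyphenyl)ethyl]phenoxy}phenol, via α'-phenylselanyl enone 15 (not isolated), via selenoxide 16 (not isolated), via cyclohexa-2,5-dienone 17 (not isolated)
Conditions: LiN(iPr)2 (LDA, 1.1 equiv), THF, −78 °C; PhSeBr, −78 °C; then 30% H2O2, pyridine, THF/CH2Cl2, 0 °C to rt
Reagents that add atoms: none
Why: Kinetic α'-deprotonation, α-selenenylation and selenoxide syn-elimination (Reich dehydrogenation) should place a C5–C6 double bond, and the resulting cyclohexa-2,5-dienone with a CH2 at C4 tautomerises spontaneously to the phenol of ring C.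

**Step 10**
Reactants: 18 3-{2-[4-(benzyloxy)phenyl]ethyl}-2-{2-[2-(3-bromo-4,5-dimethoxyphenyl)ethyl]phenoxy}phenol
Product: 19 4-{2-[4-(benzyloxy)phenyl]ethyl}-3-{2-[2-(3-bromo-4,5-dimethoxyphenyl)ethyl]phenoxy}-2-hydroxybenzaldehyde
Conditions: MgCl2, Et3N, (CH2O)n, MeCN, reflux
Reagents that add atoms: paraformaldehyde (as formaldehyde), C=O
Why: Magnesium-phenoxide-directed ortho-formylation (Casnati–Skattebøl) can only occur at C4 of ring C, the one free position ortho to the hydroxyl, because the other ortho carbon carries the aryloxy group.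

**Step 11**
Reactants: 19 4-{2-[4-(benzyloxy)phenyl]ethyl}-3-{2-[2-(3-bromo-4,5-dimethoxyphenyl)ethyl]phenoxy}-2-hydroxybenzaldehyde
Product: 21 4-{2-[4-(benzyloxy)phenyl]ethyl}-3-{2-[2-(3-bromo-4,5-dimethoxyphenyl)ethyl]phenoxy}benzene-1,2-diol, via aryl formate 20 (not isolated)
Conditions: 30% H2O2, aq. NaOH, THF, 0 °C, under argon; then dilute HCl
Reagents that add atoms: hydrogen peroxide, OO
Why: Dakin oxidation, in which hydroperoxide adds to the ortho-hydroxy aldehyde, aryl migration gives the formate and this is saponified in the same pot to the catechol.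

**Step 12**
Reactants: 21 4-{2-[4-(benzyloxy)phenyl]ethyl}-3-{2-[2-(3-bromo-4,5-dimethoxyphenyl)ethyl]phenoxy}benzene-1,2-diol
Product: 22 1-{2-[4-(benzyloxy)phenyl]ethyl}-2-{2-[2-(3-bromo-4,5-dimethoxyphenyl)ethyl]phenoxy}-3,4-dimethoxybenzene
Conditions: MeI, K2CO3, DMF, rt (crude 21 used directly)
Reagents that add atoms: iodomethane, CI
Why: Williamson O-methylation of both catechol hydroxyls masks ring C before the ring B phenol is released and removes the air-sensitive catechol.

**Step 13**
Reactants: 22 1-{2-[4-(benzyloxy)phenyl]ethyl}-2-{2-[2-(3-bromo-4,5-dimethoxyphenyl)ethyl]phenoxy}-3,4-dimethoxybenzene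
Product: 23 4-[2-(2-{2-[2-(3-bromo-4,5-dimethoxyphenyl)ethyl]phenoxy}-3,4-dimethoxyphenyl)ethyl]phenol
Conditions: BCl3, C6HMe5, CH2Cl2, −78 °C
Reagents that add atoms: none
Why: Lewis-acid debenzylation with BCl3 and pentamethylbenzene as benzyl-cation scavenger cleaves aryl benzyl ethers at −78 °C while the aryl methyl ethers and the aryl bromide, which hydrogenolysis would endanger, should remain.

**Step 14**
Reactants: 23 4-[2-(2-{2-[2-(3-bromo-4,5-dimethoxyphenyl)ethyl]phenoxy}-3,4-dimethoxyphenyl)ethyl]phenol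
Product: 24 tetra-O-methyl ether of the target macrocycle (two OMe on ring A and two on ring C)
Conditions: CuI (20 mol %), N,N-dimethylglycine (60 mol %), Cs2CO3, 1,4-dioxane, 100 °C, syringe-pump addition to 2 mM
Reagents that add atoms: none
Why: Intramolecular Ullmann diaryl ether synthesis under ligand-accelerated copper catalysis at high dilution should join the ring B phenoxide to the bromine-bearing carbon of ring A, the only reactive pair left in the molecule.

**Step 15**
Reactants: 24 tetra-O-methyl ether of the target macrocycle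
Product: 25 target tetraphenolic macrocyclic bis(bibenzyl) CNP0114693.0
Conditions: BBr3, CH2Cl2, −78 °C to rt; then H2O
Reagents that add atoms: none
Why: BBr3 demethylation cleaves the four aryl methyl ethers by Lewis-acid complexation and bromide attack on methyl, whereas the two diaryl ethers cannot be cleaved in this way.

**Compound list**

1 | 2-hydroxybenzyl alcohol | OCc1ccccc1O | starting material
2 | (2-hydroxybenzyl)triphenylphosphonium bromide | Oc1ccccc1C[P+](c1ccccc1)(c1ccccc1)c1ccccc1.[Br-] | intermediate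
3 | 3-bromo-4,5-dimethoxybenzaldehyde | COc1cc(C=O)cc(Br)c1OC | starting material
4 | 2-[2-(3-bromo-4,5-dimethoxyphenyl)ethenyl]phenol (E/Z mixture, E isomer drawn) | Oc1ccccc1/C=C/c1cc(Br)c(OC)c(OC)c1 | intermediate
5 | 2-[2-(3-bromo-4,5-dimethoxyphenyl)ethyl]phenol | Oc1ccccc1CCc1cc(Br)c(OC)c(OC)c1 | intermediate
6 | cyclohexane-1,3-dione | O=C1CCCC(=O)C1 | starting material
7 | 2-diazocyclohexane-1,3-dione | O=C1CCCC(=O)C1=[N+]=[N-] | intermediate
8 | 2-{2-[2-(3-bromo-4,5-dimethoxyphenyl)ethyl]phenoxy}cyclohexane-1,3-dione (diketo tautomer drawn) | O=C1CCCC(=O)C1Oc1ccccc1CCc1cc(Br)c(OC)c(OC)c1 | intermediate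
9 | 2-{2-[2-(3-bromo-4,5-dimethoxyphenyl)ethyl]phenoxy}-3-methoxycyclohex-2-en-1-one | COC1=C(Oc2ccccc2CCc2cc(Br)c(OC)c(OC)c2)C(=O)CCC1 | intermediate
10 | 2-[4-(benzyloxy)phenyl]ethanol | OCCc1ccc(OCc2ccccc2)cc1 | starting material
11 | 1-(benzyloxy)-4-(2-bromoethyl)benzene | BrCCc1ccc(OCc2ccccc2)cc1 | intermediate
12 | {2-[4-(benzyloxy)phenyl]ethyl}magnesium bromide | Br[Mg]CCc1ccc(OCc2ccccc2)cc1 | intermediate
13 | 1-{2-[4-(benzyloxy)phenyl]ethyl}-2-{2-[2-(3-bromo-4,5-dimethoxyphenyl)ethyl]phenoxy}-3-methoxycyclohex-2-en-1-ol (racemic, present as its magnesium alkoxide) | COC1=C(Oc2ccccc2CCc2cc(Br)c(OC)c(OC)c2)C(O)(CCc2ccc(OCc3ccccc3)cc2)CCC1 | intermediate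
14 | 3-{2-[4-(benzyloxy)phenyl]ethyl}-2-{2-[2-(3-bromo-4,5-dimethoxyphenyl)ethyl]phenoxy}cyclohex-2-en-1-one | O=C1CCCC(CCc2ccc(OCc3ccccc3)cc2)=C1Oc1ccccc1CCc1cc(Br)c(OC)c(OC)c1 | intermediate
15 | 6-(phenylselanyl) derivative of enone 14 (racemic) | O=C1C([Se]c2ccccc2)CCC(CCc2ccc(OCc3ccccc3)cc2)=C1Oc1ccccc1CCc1cc(Br)c(OC)c(OC)c1 | intermediate
16 | 6-(phenylseleninyl) derivative of enone 14 (selenoxide, mixture of diastereomers) | O=C1C([Se](=O)c2ccccc2)CCC(CCc2ccc(OCc3ccccc3)cc2)=C1Oc1ccccc1CCc1cc(Br)c(OC)c(OC)c1 | intermediate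
17 | 3-{2-[4-(benzyloxy)phenyl]ethyl}-2-{2-[2-(3-bromo-4,5-dimethoxyphenyl)ethyl]phenoxy}cyclohexa-2,5-dien-1-one | O=C1C=CCC(CCc2ccc(OCc3ccccc3)cc2)=C1Oc1ccccc1CCc1cc(Br)c(OC)c(OC)c1 | intermediate
18 | 3-{2-[4-(benzyloxy)phenyl]ethyl}-2-{2-[2-(3-bromo-4,5-dimethoxyphenyl)ethyl]phenoxy}phenol | Oc1cccc(CCc2ccc(OCc3ccccc3)cc2)c1Oc1ccccc1CCc1cc(Br)c(OC)c(OC)c1 | intermediate
19 | 4-{2-[4-(benzyloxy)phenyl]ethyl}-3-{2-[2-(3-bromo-4,5-dimethoxyphenyl)ethyl]phenoxy}-2-hydroxybenzaldehyde | O=Cc1ccc(CCc2ccc(OCc3ccccc3)cc2)c(Oc2ccccc2CCc2cc(Br)c(OC)c(OC)c2)c1O | intermediate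
20 | 4-{2-[4-(benzyloxy)phenyl]ethyl}-3-{2-[2-(3-bromo-4,5-dimethoxyphenyl)ethyl]phenoxy}-2-hydroxyphenyl formate | O=COc1ccc(CCc2ccc(OCc3ccccc3)cc2)c(Oc2ccccc2CCc2cc(Br)c(OC)c(OC)c2)c1O | intermediate
21 | 4-{2-[4-(benzyloxy)phenyl]ethyl}-3-{2-[2-(3-bromo-4,5-dimethoxyphenyl)ethyl]phenoxy}benzene-1,2-diol | Oc1ccc(CCc2ccc(OCc3ccccc3)cc2)c(Oc2ccccc2CCc2cc(Br)c(OC)c(OC)c2)c1O | intermediate
22 | 1-{2-[4-(benzyloxy)phenyl]ethyl}-2-{2-[2-(3-bromo-4,5-dimethoxyphenyl)ethyl]phenoxy}-3,4-dimethoxybenzene | COc1ccc(CCc2ccc(OCc3ccccc3)cc2)c(Oc2ccccc2CCc2cc(Br)c(OC)c(OC)c2)c1OC | intermediate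
23 | 4-[2-(2-{2-[2-(3-bromo-4,5-dimethoxyphenyl)ethyl]phenoxy}-3,4-dimethoxyphenyl)ethyl]phenol | COc1ccc(CCc2ccc(O)cc2)c(Oc2ccccc2CCc2cc(Br)c(OC)c(OC)c2)c1OC | intermediate
24 | tetra-O-methyl ether of the target macrocycle | COc1cc2cc(c1OC)Oc1ccc(cc1)CCc1ccc(OC)c(OC)c1Oc1ccccc1CC2 | intermediate
25 | target macrocyclic bis(bibenzyl) tetraphenol CNP0114693.0 | Oc1cc2cc(c1O)Oc1ccc(cc1)CCc1ccc(O)c(O)c1Oc1ccccc1CC2 | target

**Step count and risks**

Total steps: 15. Longest linear sequence: 13 steps (1, 2, 3, 5, 6, 8, 9, 10, 11, 12, 13, 14, 15).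

Steps most likely to fail:

1. Step 5. The carbenoid may be diverted into Wolff ring contraction, into attack on the electron-rich arenes, or into a second insertion at the enol hydroxyl of the product, so that conversion of 5 stalls. The fallback sets out from 5 and keeps the C–O bond at a non-aromatic carbon but forms it by nucleophilic opening. The potassium phenoxide of 5 (KH, THF/DMPU, 60 °C) should open commercial 2,3-epoxycyclohexan-1-one at C2 to give trans-2-{2-[2-(3-bromo-4,5-dimethoxyphenyl)ethyl]phenoxy}-3-hydroxycyclohexan-1-one F1. This should lose water in the same pot to 2-{2-[2-(3-bromo-4,5-dimethoxyphenyl)ethyl]phenoxy}cyclohex-2-en-1-one F2. 1,2-Addition of Grignard reagent 12 (CeCl3, THF, −78 °C) should then give the tertiary allylic alcohol 1-{2-[4-(benzyloxy)phenyl]ethyl}-2-{2-[2-(3-bromo-4,5-dimethoxyphenyl)ethyl]phenoxy}cyclohex-2-en-1-ol F3. Dauben oxidative transposition with pyridinium chlorochromate, [C5H5NH][CrO3Cl], in CH2Cl2 returns to the route at 14.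

2. Step 8. The Grignard reagent may deprotonate 9 at C6 instead of adding to the hindered carbonyl next to the aryloxy group, and Wurtz homocoupling may consume the bromide during magnesium insertion. The fallback sets out from 8 and replaces 1,2-addition/transposition by conjugate addition–elimination. Oxalyl chloride with catalytic DMF in CH2Cl2 should give 3-chloro-2-{2-[2-(3-bromo-4,5-dimethoxyphenyl)ethyl]phenoxy}cyclohex-2-en-1-one F4. The magnesium cuprate from 12 and CuBr·SMe2 (THF, −78 to 0 °C) should displace chloride and return to the route at 14.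

3. Step 14. Intermolecular etherification may outrun closure of the strained 17-membered ring, and the hindered, electron-rich ring A bromide may be reduced at 100 °C before it couples. The fallback sets out from 23 and closes the same bond by oxidative coupling at room temperature. Miyaura borylation (PdCl2(dppf), B2pin2, KOAc, dioxane, 90 °C) should give the pinacol boronate 4-[2-(2-{2-[2-(3,4-dimethoxy-5-(4,4,5,5-tetramethyl-1,3,2-dioxaborolan-2-yl)phenyl)ethyl]phenoxy}-3,4-dimethoxyphenyl)ethyl]phenol F5. Periodate cleavage of the pinacol (NaIO4, NH4OAc, acetone/H2O) should give the boronic acid (5-{2-[2-(6-{2-(4-hydroxyphenyl)ethyl}-2,3-dimethoxyphenoxy)phenyl]ethyl}-2,3-dimethoxyphenyl)boronic acid F6. Chan–Lam–Evans coupling (Cu(OAc)2, Et3N, 4 Å molecular sieves, O2, CH2Cl2, rt, high dilution) returns to the route at 24.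

**Further compounds**

F1 | step 5 | trans-2-{2-[2-(3-bromo-4,5-dimethoxyphenyl)ethyl]phenoxy}-3-hydroxycyclohexan-1-one (racemic, one enantiomer drawn) | O=C1CCC[C@@H](O)[C@@H]1Oc1ccccc1CCc1cc(Br)c(OC)c(OC)c1
F2 | step 5 | 2-{2-[2-(3-bromo-4,5-dimethoxyphenyl)ethyl]phenoxy}cyclohex-2-en-1-one | O=C1CCCC=C1Oc1ccccc1CCc1cc(Br)c(OC)c(OC)c1
F3 | step 5 | 1-{2-[4-(benzyloxy)phenyl]ethyl}-2-{2-[2-(3-bromo-4,5-dimethoxyphenyl)ethyl]phenoxy}cyclohex-2-en-1-ol (racemic) | OC1(CCc2ccc(OCc3ccccc3)cc2)CCCC=C1Oc1ccccc1CCc1cc(Br)c(OC)c(OC)c1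
F4 | step 8 | 3-chloro-2-{2-[2-(3-bromo-4,5-dimethoxyphenyl)ethyl]phenoxy}cyclohex-2-en-1-one | O=C1CCCC(Cl)=C1Oc1ccccc1CCc1cc(Br)c(OC)c(OC)c1
F5 | step 14 | 4-[2-(2-{2-[2-(3,4-dimethoxy-5-(4,4,5,5-tetramethyl-1,3,2-dioxaborolan-2-yl)phenyl)ethyl]phenoxy}-3,4-dimethoxyphenyl)ethyl]phenol | COc1ccc(CCc2ccc(O)cc2)c(Oc2ccccc2CCc2cc(B3OC(C)(C)C(C)(C)O3)c(OC)c(OC)c2)c1OC
F6 | step 14 | (5-{2-[2-(6-{2-(4-hydroxyphenyl)ethyl}-2,3-dimethoxyphenoxy)phenyl]ethyl}-2,3-dimethoxyphenyl)boronic acid | COc1ccc(CCc2ccc(O)cc2)c(Oc2ccccc2CCc2cc(B(O)O)c(OC)c(OC)c2)c1OC
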